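Watch the second end groups. Amber and green are identical charges, and your decision is whether the extra days of green are worth waiting for.

| setting | Friday's | Sunday's | Thursday's | amber | green |
|---|---|---|---|---|---|
| first end groups | 0.75 M | 1.1 M | 1.5 M | 1.5 M | 1.5 M |
| second end groups | 0.90 equiv | 0.90 equiv | 0.90 equiv | 0.900 equiv | 0.900 equiv |
| one-sided end groups | 0.075 M | 0.075 M | 0.075 M | 0.0750 M | 0.0750 M |
| protic impurity | 0.030 M | 0.030 M | 0.015 M | 0.0300 M | 0.0300 M |
| remark | run made earlier | run made earlier | run made earlier |  |  |
| time |  |  |  | 3.0 d | 6.0 d |

- Friday's (time / d: links / %, first end groups / %): 0.250: 25.6, 58.5; 0.625: 44.0, 42.1; 1.67: 64.3, 23.1; 4.00: 75.9, 10.2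
- Sunday's (time / d: links / %, first end groups / %): 0.417: 46.2, 44.6; 1.25: 68.2, 21.8; 2.50: 76.2, 14.5; 4.00: 82.5, 9.1
- Thursday's (time / d: links / %, first end groups / %): 0.417: 53.8, 41.5; 1.25: 75.0, 19.7; 2.50: 84.4, 10.6; 4.00: 85.7, 8.8

(scatter of a reading: 1 percentage point)

- each monomer carries two end groups and one-sided end groups one, which caps an end: a chain counts once for every two ends that are left, dead ends included; the units are half of the end groups of the two monomers charged
- what was read earlier has a scatter of 1 percentage point, one standard deviation

1. which of the two ends with the longer chains by the average number of monomer units in a chain (unreacted monomers counted as chains of one) ("neither" if they lie within 10%) (amber / green / neither)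
2. average number of monomer units in a chain (unreacted monomers counted as chains of one) at the end, amber
3. average number of monomer units in a chain (unreacted monomers counted as chains of one) at the end, green

Write [L] for links and [B] for second end groups. Each link removes one chain, so the chains are [U] − [L], where [U] is the concentration of units, here 1.43 M, and the length is [U] divided by the chains.

In Sunday's run at 1.25 d, links and first end groups fall short of the charge by 0.110 M, close to the 0.105 M of one-sided end groups and protic impurity together. In Thursday's run, with less impurity, the shortfall is 0.0795 M. So I let each of those take one first end early.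

What counts afterwards is the gap, the first end groups left after those early losses minus the second end groups charged: 0.0450 M in amber and green. First ends stay more plentiful than second ends, which makes second end groups the limiting reagent, and d[B]/dt = −k[B]([B] + gap).

Sunday's gap is 0.00500 M, so 1/[B] climbs nearly in a straight line there, and its 1.25 d reading gives k = 2.53 L mol⁻¹ d⁻¹. Integrating, I get [B] = 0.0992 M for amber and 0.0431 M for green, so lengths of 8.18 and 12.1. I would wait for green.

The forecast says green, with 7.9 and 11.8, a little below mine; it takes k as 2.4, where I read 2.53 L mol⁻¹ d⁻¹. It rests on the same early loss: “cap and impurity each quickly consume one first end”.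

The flask gives 7.92 for amber and 11.8 for green, so green ends longer.

    first end groups + protic impurity → quenched substrate (k = 18.0 L mol⁻¹ h⁻¹)
    first end groups + one-sided end groups → capped ends (k = 1.10 L mol⁻¹ h⁻¹)
    first end groups + second end groups → links (k = 0.100 L mol⁻¹ h⁻¹)

In green, the half-life of first end groups by the link step is 0.41 d at 0.274 d but 6.3 d at 6.00 d, far longer. Links in green move from 83.0% at 3.00 d, where amber ends with the same 83.0% and a length of 7.92, to 86.9% at 6.00 d, where green's length is 11.8. Read green at 10 d: the same gap and k give [B] = 0.0202 M and a length of 15.0. The computed length is 14.7.

The runs were computed with made-up constants; noise was put on by code.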